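The cycloheptene ring is disconnected (azulene numbering) between C4–C5 and C8–C8a into a four-carbon dienyl anisate (C5–C8) and the three-carbon unit C4–C3a–C8a of the cyclopentanone. The route exploits the C6=C7 olefin flanked by sp3 C5 and C8 and the quaternary C8a next to the C1 ketone: the pattern left by a divinylcyclopropane rearrangement of a cyclopentenone. In one operation an acyclic diazo ynone closes ring A (the cyclopentenone) by carbene/alkyne metathesis, the transposed vinylcarbenoid cyclopropanates the diene, and a Cope shift delivers the hydroazulene with C8 and C8a set. Markovnikov hydration of the remaining C3a=C4 olefin then installs the tertiary alcohol.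

Key step: step 6

Remark 1: the azulene numbering of the target (C1 ketone, C3 isopropyl carbon, C3a carbinol carbon, C4, C5, C6 methyl-bearing olefin carbon, C7, C8 ester carbon, C8a angular carbon) is used for the corresponding atoms of all intermediates.
Remark 2 (assumption): (R)-DTBM-SEGPHOS is written as the ligand enantiomer that gives the 5R ketone in step 2; should the first run show the opposite sense, the S ligand is used.
Remark 3: rhodium-bound carbenoids in step 6 are catalyst-bound transients and are not numbered; the first metal-free species after loss of N2 is the divinylcyclopropane 12.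

Step 1
Reactants: 1 2-methylpropanal; 2 diethyl (2-oxobutyl)phosphonate
Product: 3 (4E)-6-methylhept-4-en-3-one
Conditions: Ba(OH)2 (activated), THF/H2O (40:1), 20 °C
Reagents that add atoms: none
Why: Horner–Wadsworth–Emmons olefination of a stabilized β-keto phosphonate anion with an unhindered aldehyde should give the E-enone under conditions mild enough not to enolize the aldehyde.

Step 2
Reactants: 3 (4E)-6-methylhept-4-en-3-one; 4 ethynyltri(propan-2-yl)silane
Product: 5 (5R)-6-methyl-5-{[tri(propan-2-yl)silyl]ethynyl}heptan-3-one
Conditions: [Rh(OAc)(C2H4)2]2 (2.5 mol %), (R)-DTBM-SEGPHOS (6 mol %), 4 (2 equiv), 1,4-dioxane, 80 °C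
Reagents that add atoms: none
Why: Rhodium-catalysed asymmetric conjugate alkynylation of a linear E-enone, in which the bulky silyl group suppresses alkyne dimerization and the bisphosphine-bound rhodium acetylide adds to one enone face, should set the 5R centre (the later C3) under catalyst control.

Step 3
Reactants: 5 (5R)-6-methyl-5-{[tri(propan-2-yl)silyl]ethynyl}heptan-3-one
Product: 7 (5R)-2-diazo-6-methyl-5-{[tri(propan-2-yl)silyl]ethynyl}heptan-3-one, via α-trifluoroacetyl ketone 6 (not isolated)
Conditions: LiN(SiMe3)2, THF, −78 °C; CF3CO2CH2CF3; aqueous HCl work-up, crude 6 used at once; then MsN3, Et3N, H2O (1 equiv), MeCN, 20 °C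
Reagents that add atoms: methanesulfonyl azide, CS(=O)(=O)N=[N+]=[N-]; 2,2,2-trifluoroethyl trifluoroacetate, O=C(OCC(F)(F)F)C(F)(F)F (its trifluoroacetyl group is carried only in 6)
Why: Detrifluoroacetylative (Regitz-type) diazo transfer, in which the amide base should deprotonate the ethyl CH2 kinetically because the other α-methylene is shielded by the branched C5, Claisen trifluoroacetylation then activates only that carbon for diazo transfer, and the C5 centre is not touched.

Step 4
Reactants: 7 (5R)-2-diazo-6-methyl-5-{[tri(propan-2-yl)silyl]ethynyl}heptan-3-one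
Product: 8 (5R)-2-diazo-5-ethynyl-6-methylheptan-3-one
Conditions: Bu4NF, AcOH (1:1), THF, 0 °C
Reagents that add atoms: none
Why: Fluoride-induced protodesilylation of the alkynylsilane, buffered with acetic acid so that the α-diazo ketone and the C5 centre survive, should free the terminal alkyne needed for the metathesis step.

Step 5
Reactants: 9 3-methylbut-2-enal; 10 4-methoxybenzoyl chloride
Product: 11 (1E)-3-methylbuta-1,3-dien-1-yl 4-methoxybenzoate
Conditions: KOtBu, THF, −78 °C; then 10, −78 → 0 °C
Reagents that add atoms: none
Why: γ-Deprotonation of the enal gives the potassium dienolate, whose O-acylation (dienol ester formation) at low temperature should give the 1E-dienyl ester, the geometry that later fixes C8.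

Step 6
Reactants: 8 (5R)-2-diazo-5-ethynyl-6-methylheptan-3-one; 11 (1E)-3-methylbuta-1,3-dien-1-yl 4-methoxybenzoate
Product: 13 (3R,8R,8aS)-6,8a-dimethyl-1-oxo-3-(propan-2-yl)-1,2,3,5,8,8a-hexahydroazulen-8-yl 4-methoxybenzoate, via cis-divinylcyclopropane 12 (not isolated)
Conditions: Rh2(O2CCPh3)4 (1 mol %), 11 (4 equiv), PhMe, −20 → 20 °C, slow addition of 8; then 120 °C (sealed)
Reagents that add atoms: none
Why: Loss of N2 gives an α-keto rhodium carbenoid at C8a that adds to the tethered alkyne (carbene/alkyne metathesis), closing the cyclopentenone and moving the carbenoid to C4; this vinylcarbenoid cyclopropanates the terminal C5=C6 bond of 11 (bonds C4–C5 and C4–C6), and the cis-divinylcyclopropane 12 undergoes the divinylcyclopropane–cycloheptadiene (Cope) rearrangement, which breaks C4–C6 and forms C8–C8a. The closest known reaction types are carbene/alkyne metathesis cascades of alkynyl diazo ketones that end in olefin cyclopropanation, the tandem cyclopropanation/Cope formal [4+3] of rhodium vinylcarbenoids with dienes, and the thermal rearrangement of 3-(2-vinylcyclopropyl)-2-methylcyclopentenones to angular-methyl hydroazulenones. The five-membered ring closes by 5-exo-dig attack of the carbenoid carbon on the alkyne, and the seven-membered ring closes by a [3,3]-sigmatropic shift through the boat transition state with both vinyl arms over the cyclopropane, so both ring olefins are cis. In that boat the E-anisoyloxy group at C8 points outward and the C8a methyl inward, which places H8 and the methyl cis (8-O trans to 8a-CH3; 8R, 8aS), while the C3 isopropyl group makes C8 bond to the opposite face of the cyclopentenone, because the diastereomeric boat would hold the isopropyl group under the forming ring. The step needs alkyne capture to outrun 1,2-hydride shift from the α-methyl group (five-membered tether, bulky triphenylacetate ligands, low temperature), capture of the vinylcarbenoid by the diene (slow addition of 8 into excess 11, whose unhindered electron-rich CH2 terminus is the reactive olefin carbon), and convergence of the cyclopropane isomers (trans isomers should epimerize through reversible homolysis of the doubly allylic C4–C6 bond at 120 °C, and only the cis isomer with the isopropyl group exo drains to 13).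

Step 7
Reactants: 13 (3R,8R,8aS)-6,8a-dimethyl-1-oxo-3-(propan-2-yl)-1,2,3,5,8,8a-hexahydroazulen-8-yl 4-methoxybenzoate
Product: 14 (3R,3aS,8R,8aR)-3a-hydroxy-6,8a-dimethyl-1-oxo-3-(propan-2-yl)-1,2,3,3a,4,5,8,8a-octahydroazulen-8-yl 4-methoxybenzoate (target)
Conditions: Co(acac)2 (20 mol %), PhSiH3 (2.5 equiv), O2 (1 atm), THF, 0 → 20 °C
Reagents that add atoms: dioxygen, O=O
Why: Mukaiyama hydration (metal hydride hydrogen atom transfer) should deliver H to the unhindered C4 and give the tertiary C3a radical, which is expected to capture O2 on the convex β-face syn to the angular methyl to give the cis-fused carbinol (as in 14β-hydroxylation of steroidal 14-olefins), while the C6=C7 olefin, deactivated and shielded by the allylic ester, should react more slowly.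

Compound list
1 | 2-methylpropanal | CC(C)C=O | starting material
2 | diethyl (2-oxobutyl)phosphonate | CCC(=O)CP(=O)(OCC)OCC | starting material
3 | (4E)-6-methylhept-4-en-3-one | CCC(=O)/C=C/C(C)C | intermediate
4 | ethynyltri(propan-2-yl)silane | C#C[Si](C(C)C)(C(C)C)C(C)C | starting material
5 | (5R)-6-methyl-5-{[tri(propan-2-yl)silyl]ethynyl}heptan-3-one | CCC(=O)C[C@H](C(C)C)C#C[Si](C(C)C)(C(C)C)C(C)C | intermediate
6 | (6R)-1,1,1-trifluoro-3,7-dimethyl-6-{[tri(propan-2-yl)silyl]ethynyl}octane-2,4-dione (C3 epimers, largely enolized) | CC(C(=O)C(F)(F)F)C(=O)C[C@H](C(C)C)C#C[Si](C(C)C)(C(C)C)C(C)C | intermediate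
7 | (5R)-2-diazo-6-methyl-5-{[tri(propan-2-yl)silyl]ethynyl}heptan-3-one | CC(=[N+]=[N-])C(=O)C[C@H](C(C)C)C#C[Si](C(C)C)(C(C)C)C(C)C | intermediate
8 | (5R)-2-diazo-5-ethynyl-6-methylheptan-3-one | CC(=[N+]=[N-])C(=O)C[C@H](C(C)C)C#C | intermediate
9 | 3-methylbut-2-enal | CC(C)=CC=O | starting material
10 | 4-methoxybenzoyl chloride | COc1ccc(cc1)C(Cl)=O | starting material
11 | (1E)-3-methylbuta-1,3-dien-1-yl 4-methoxybenzoate | COc1ccc(cc1)C(=O)O/C=C/C(C)=C | intermediate
12 | (1E)-2-{(1S,2R)-1-methyl-2-[(5R)-2-methyl-3-oxo-5-(propan-2-yl)cyclopent-1-en-1-yl]cyclopropyl}ethen-1-yl 4-methoxybenzoate | COc1ccc(cc1)C(=O)O/C=C/[C@@]2(C)C[C@H]2C3=C(C)C(=O)C[C@@H]3C(C)C | intermediate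
13 | (3R,8R,8aS)-6,8a-dimethyl-1-oxo-3-(propan-2-yl)-1,2,3,5,8,8a-hexahydroazulen-8-yl 4-methoxybenzoate | COc1ccc(cc1)C(=O)O[C@@H]2C=C(C)CC=C3[C@@H](C(C)C)CC(=O)[C@]23C | intermediate
14 | (3R,3aS,8R,8aR)-3a-hydroxy-6,8a-dimethyl-1-oxo-3-(propan-2-yl)-1,2,3,3a,4,5,8,8a-octahydroazulen-8-yl 4-methoxybenzoate | COc1ccc(C(=O)O[C@@H]2C=C(C)CC[C@]3(O)[C@@H](C(C)C)CC(=O)[C@]23C)cc1 | target

Total step count: 7. Longest linear sequence: 6 steps (steps 1, 2, 3, 4, 6, 7); step 5 supplies the diene.

Steps most likely to fail

Step 6. Bimolecular capture of the short-lived vinylcarbenoid by the diene may lose to carbene dimerization or azine formation with unreacted 8, or the trans-divinylcyclopropanes may decompose by homo-1,5-hydrogen shift before they epimerize. The fallback sets out from 8 and comes back at 13; it separates ring formation from carbene transfer. Slow addition of 8 to Rh2(OAc)4 in wet CH2Cl2 should end the carbene/alkyne metathesis by O–H insertion with water and give (4R)-3-(hydroxymethyl)-2-methyl-4-(propan-2-yl)cyclopent-2-en-1-one F1. MnO2 oxidation of the allylic alcohol then gives (5R)-2-methyl-3-oxo-5-(propan-2-yl)cyclopent-1-ene-1-carbaldehyde F2, and condensation with 2-(trifluoromethyl)benzenesulfonohydrazide gives the N-sulfonylhydrazone F3. Treating F3 with NaH and Rh2(OAc)4 in the presence of 11 at 0–40 °C releases the vinyldiazo compound slowly (Bamford–Stevens), so the same vinylcarbenoid meets the diene under diazo-starved conditions; the cyclopropane mixture containing 12 is then heated to 13.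

Step 7. The C3a radical may capture oxygen on the α-face, anti to the angular methyl, or hydrogen atom transfer may also engage the C6=C7 olefin. The fallback sets out from 13 and comes back at 14; it uses polar anti addition, which turns an α-face preference of external reagents to advantage. Hg(O2CCF3)2 in THF/H2O at 0 °C should form the mercurinium ion on the α-face, and water opens it at the tertiary C3a from the β-face to give the 4α-(trifluoroacetoxymercurio) 3aβ-carbinol F4. Brief reductive demercuration with alkaline NaBH4 at 0 °C then gives 14.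

Step 3. Deprotonation may occur at the C4 methylene of 5 instead of the ethyl CH2, giving the regioisomeric diazo ketone. The fallback sets out from 5 and comes back at 7; it replaces the kinetic enolate by thermodynamically controlled aminomethylenation. Heating 5 with N,N-dimethylformamide dimethyl acetal at 100 °C should condense at the less hindered ethyl CH2 and give the enaminone F5, which can be purified from any regioisomer. Deformylative diazo transfer with 4-methylbenzenesulfonyl azide in MeCN then gives 7.

Further compounds
F1 | step 6 | (4R)-3-(hydroxymethyl)-2-methyl-4-(propan-2-yl)cyclopent-2-en-1-one | CC1=C(CO)[C@@H](C(C)C)CC1=O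
F2 | step 6 | (5R)-2-methyl-3-oxo-5-(propan-2-yl)cyclopent-1-ene-1-carbaldehyde | CC1=C(C=O)[C@@H](C(C)C)CC1=O
F3 | step 6 | N′-{(E)-[(5R)-2-methyl-3-oxo-5-(propan-2-yl)cyclopent-1-en-1-yl]methylidene}-2-(trifluoromethyl)benzenesulfonohydrazide | CC1=C(/C=N/NS(=O)(=O)c2ccccc2C(F)(F)F)[C@@H](C(C)C)CC1=O
F4 | step 7 | 4α-[(trifluoroacetoxy)mercurio] derivative of 14 (3aβ-OH, 4α-Hg) | COc1ccc(cc1)C(=O)O[C@@H]2C=C(C)C[C@H]([Hg]OC(=O)C(F)(F)F)[C@]3(O)[C@@H](C(C)C)CC(=O)[C@]23C
F5 | step 3 | (1E,6R)-1-(dimethylamino)-2,7-dimethyl-6-{[tri(propan-2-yl)silyl]ethynyl}oct-1-en-3-one | CN(C)/C=C(\C)C(=O)C[C@H](C(C)C)C#C[Si](C(C)C)(C(C)C)C(C)C
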